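**Plan**

1. The target is 2,4-dibromo-6-(2,3,4-tribromo-6-methoxyphenoxy)phenol and has no stereocentre. Ring A is the tribromo(methoxy)phenyl ring; ring B is the phenol ring, numbered C1 (OH), C2 (Br), C3 (H), C4 (Br), C5 (H), C6 (O–ring A).
2. Feature used: in ring B the brominated C2 sits between oxygen-bearing C1 and unsubstituted C3. This is the pattern left when a CBr unit from dibromocarbene is inserted into the C(OSi)=CH bond of a five-membered silyl enol ether.
3. Retrosynthesis: cut C4–Br of ring B, then O–Si, then C1–C2 and C2–C3 (C2 leaves as CBr2), which gives a 2-aryloxy-3-silyloxycyclopenta-1,3-diene. Next cut its C6–O(aryl) bond to a tribromoguaiacol and cyclopentenone oxide, and two C–Br bonds of ring A back to 5-bromoguaiacol.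
4. Forward: ring A is bought and brominated. Cyclopent-2-enone supplies C1 and C3–C6 and is joined to ring A through the ether oxygen (epoxide opening, dehydration). The enone is silylated to the diene, and ring B arises in step 5 when the five-membered ring takes up the carbene carbon as C2. Desilylation and one bromination finish.
5. Stereochemistry: none to set. The epoxide, hydroxy ketone and cyclopropane on the way are racemic, and their centres are erased by elimination or aromatization.

Key step: step 5

Remark: 5-bromo-2-methoxyphenol, cyclopent-2-en-1-one and bromoform are taken as purchased. The silyl group of the ring-expansion substrate is tert-butyldimethylsilyl, so ring B is first obtained as its silyl ether.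

**Route**

Step 1
Reactants: 1 5-bromo-2-methoxyphenol
Product: 2 2,3,4-tribromo-6-methoxyphenol
Conditions: Br2 (2.1 equiv), AcOH, rt
Reagents that add atoms: bromine, BrBr
Why: Electrophilic aromatic bromination in which the free hydroxyl is the dominant director: its para and its open ortho position are the only carbons it activates, the last CH is merely ortho to OMe and meta to OH, so two equivalents of bromine should stop at the 4,5,6-tribromoguaiacol pattern.

Step 2
Reactants: 3 cyclopent-2-en-1-one
Product: 4 6-oxabicyclo[3.1.0]hexan-2-one
Conditions: H2O2 (30% aq.), NaOH (cat.), MeOH, 0 °C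
Reagents that add atoms: hydrogen peroxide, OO
Why: Weitz–Scheffer nucleophilic epoxidation: hydroperoxide adds in conjugate fashion and the enolate closes the oxirane with loss of hydroxide; the cis ring fusion is the only one possible and the product is racemic.

Step 3
Reactants: 2 2,3,4-tribromo-6-methoxyphenol; 4 6-oxabicyclo[3.1.0]hexan-2-one
Product: 6 2-(2,3,4-tribromo-6-methoxyphenoxy)cyclopent-2-en-1-one, via hydroxy ketone 5 (not isolated)
Conditions: Cs2CO3 (0.3 equiv), DMF, 50 °C
Reagents that add atoms: none
Why: Base-mediated opening of an α,β-epoxy ketone by a phenoxide at the carbonyl-activated α-carbon (SN2, giving trans hydroxy ketone 5) followed by E1cB loss of water is the established way from cycloalkenone oxides to 2-aryloxy enones; the base is regenerated and the stereocentres of 4 and 5 vanish in the elimination.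

Step 4
Reactants: 6 2-(2,3,4-tribromo-6-methoxyphenoxy)cyclopent-2-en-1-one
Product: 7 tert-butyl(dimethyl){[5-(2,3,4-tribromo-6-methoxyphenoxy)cyclopenta-1,4-dien-1-yl]oxy}silane
Conditions: TBSOTf (1.2 equiv), Et3N (2 equiv), CH2Cl2, −78 to 0 °C; cold pentane/aq. NaHCO3 work-up, used at once
Reagents that add atoms: tert-butyldimethylsilyl trifluoromethanesulfonate, CC(C)(C)[Si](C)(C)OS(=O)(=O)C(F)(F)F
Why: Soft enolization of an enone with a silyl triflate and triethylamine removes the α′ proton (at the future C3) kinetically, as in the known conversion of cyclopent-2-enone into 2-silyloxycyclopenta-1,3-dienes; the cross-conjugated dienol ether is kept cold and used directly because cyclopentadienes undergo 1,5-hydrogen shifts and dimerize.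

Step 5
Reactants: 7 tert-butyl(dimethyl){[5-(2,3,4-tribromo-6-methoxyphenoxy)cyclopenta-1,4-dien-1-yl]oxy}silane; 8 bromoform
Product: 10 tert-butyl[2-bromo-6-(2,3,4-tribromo-6-methoxyphenoxy)phenoxy]dimethylsilane, via dibromocyclopropane 9 (not isolated)
Conditions: CHBr3 (1.5 equiv), KOtBu (3 equiv, added last in portions), pentane, −40 to 0 °C
Reagents that add atoms: bromoform (compound 8), BrC(Br)Br
Why: Potassium tert-butoxide takes HBr from bromoform (α-elimination) and the electrophilic singlet dibromocarbene adds in a concerted [2+1] step across the silyl enol ether bond of 7 (C1=C3 in ring B numbering, C2 not yet present), closing the three-membered ring of 9 with the only possible, cis, fusion. The strained C1–C3 bond of 9 then opens in a disrotatory 2π-electrocyclic (cyclopropyl-to-allyl) ionization in which the bromide syn to the five-membered ring leaves and the silyloxy oxygen pushes, so the five-membered carbocycle becomes six-membered ring B with the carbene carbon installed as C2, bonded to C1 and C3 and keeping one bromine. The cation formed is an O-silylated arenium ion that loses a proton from its CH2 group (C4) to tert-butoxide, so the diene oxidation level of 7 makes an oxidant unnecessary and the phenol emerges masked as silyl ether 10. Closest known reaction types: dihalocarbene ring expansion of cyclic silyl enol ethers to 2-halo enones, of 1-indanone silyl enol ethers to 2-halo-1-naphthols, and of cyclopentadienes and indenes to haloarenes. The two stereocentres of 9 are racemic and disappear on aromatization, so none needs control. The step needs site selectivity between the two enol ether bonds: the silyloxy-substituted one is the stronger donor, while the oxygen on C6=C5 is shared with the electron-poor, ortho-disubstituted ring A that also screens it, and adding the base last to 7 and excess bromoform at low temperature keeps tert-butoxide on the more acidic bromoform and away from the ring CH2.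

Step 6
Reactants: 10 tert-butyl[2-bromo-6-(2,3,4-tribromo-6-methoxyphenoxy)phenoxy]dimethylsilane
Product: 11 2-bromo-6-(2,3,4-tribromo-6-methoxyphenoxy)phenol
Conditions: TBAF, AcOH (1 equiv each), THF, 0 °C
Reagents that add atoms: none
Why: Fluoride-induced cleavage of an aryl silyl ether (Si–F bond formation) is fast at 0 °C, the acetic acid buffer protonates the bromophenoxide as it forms, and the methyl ether, diaryl ether and aryl bromides are inert.

Step 7
Reactants: 11 2-bromo-6-(2,3,4-tribromo-6-methoxyphenoxy)phenol
Product: 12 2,4-dibromo-6-(2,3,4-tribromo-6-methoxyphenoxy)phenol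
Conditions: Br2 (1.0 equiv), CH2Cl2–AcOH, 0 °C
Reagents that add atoms: bromine, BrBr
Why: Electrophilic aromatic bromination of a phenol whose two ortho positions are blocked (C2 Br, C6 O-aryl): the hydroxyl directs to the free para carbon C4, which should outpace the positions activated only by the diaryl ether oxygen and the deactivated ring A.

**Compound list**

1 | 5-bromo-2-methoxyphenol (5-bromoguaiacol) | COc1ccc(Br)cc1O | starting material
2 | 2,3,4-tribromo-6-methoxyphenol (4,5,6-tribromoguaiacol) | COc1cc(Br)c(Br)c(Br)c1O | intermediate
3 | cyclopent-2-en-1-one | O=C1C=CCC1 | starting material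
4 | 6-oxabicyclo[3.1.0]hexan-2-one (2,3-epoxycyclopentanone; racemic, cis-fused, one enantiomer drawn) | O=C1CC[C@H]2O[C@@H]12 | intermediate
5 | trans-3-hydroxy-2-(2,3,4-tribromo-6-methoxyphenoxy)cyclopentan-1-one (racemic, one enantiomer drawn) | O=C1CC[C@@H](O)[C@@H]1Oc1c(OC)cc(Br)c(Br)c1Br | intermediate (not isolated)
6 | 2-(2,3,4-tribromo-6-methoxyphenoxy)cyclopent-2-en-1-one | COc1cc(Br)c(Br)c(Br)c1OC1=CCCC1=O | intermediate
7 | tert-butyl(dimethyl){[5-(2,3,4-tribromo-6-methoxyphenoxy)cyclopenta-1,4-dien-1-yl]oxy}silane (2-aryloxy-3-silyloxycyclopenta-1,3-diene) | COc1cc(Br)c(Br)c(Br)c1OC1=CCC=C1O[Si](C)(C)C(C)(C)C | intermediate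
8 | bromoform | BrC(Br)Br | starting material
9 | 6,6-dibromo-1-(tert-butyldimethylsilyloxy)-2-(2,3,4-tribromo-6-methoxyphenoxy)bicyclo[3.1.0]hex-2-ene (racemic, cis-fused, one enantiomer drawn) | CC(C)(C)[Si](C)(C)O[C@]12C(Oc3c(OC)cc(Br)c(Br)c3Br)=CC[C@H]1C2(Br)Br | intermediate (not isolated)
10 | tert-butyl[2-bromo-6-(2,3,4-tribromo-6-methoxyphenoxy)phenoxy]dimethylsilane | COc1cc(Br)c(Br)c(Br)c1Oc1cccc(Br)c1O[Si](C)(C)C(C)(C)C | intermediate
11 | 2-bromo-6-(2,3,4-tribromo-6-methoxyphenoxy)phenol | COc1cc(Br)c(Br)c(Br)c1Oc1cccc(Br)c1O | intermediate
12 | 2,4-dibromo-6-(2,3,4-tribromo-6-methoxyphenoxy)phenol | COc1cc(Br)c(Br)c(Br)c1Oc1cc(Br)cc(Br)c1O | target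

**Step count**

Total steps: 7. Longest linear sequence: 6 steps (steps 1, 3, 4, 5, 6, 7 from compound 1, or steps 2 to 7 from compound 3).

**Steps most likely to fail**

Step 5. Several processes could spoil the ring expansion:
- carbene addition to the aryloxy-substituted double bond;
- deprotonation of the ring CH2 to a cyclopentadienide that is attacked unselectively, so that bromine ends up on the wrong carbon;
- a 1,5-hydrogen shift of the diene before cyclopropanation;
- premature loss of the silyl group, so that the phenoxide is attacked by further carbene.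

The fallback gives up the ring expansion and builds the diaryl ether by known arene chemistry. It sets out from compound 2. Nucleophilic aromatic substitution of 2-bromo-6-fluorobenzaldehyde (K2CO3, DMF, 100 °C), with fluoride activated by the ortho formyl group as leaving group, should give 2-bromo-6-(2,3,4-tribromo-6-methoxyphenoxy)benzaldehyde F1. Baeyer–Villiger (Dakin-type) oxidation with mCPBA in CH2Cl2, in which the ortho-oxygenated aryl group migrates, should give 2-bromo-6-(2,3,4-tribromo-6-methoxyphenoxy)phenyl formate F2. Saponification (KOH, MeOH–H2O, rt, then acid) returns to the route at compound 11, after which step 7 follows unchanged.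

Step 3. The base could isomerize or oligomerize the epoxy ketone faster than the hindered, weakly nucleophilic 2,6-disubstituted phenoxide attacks it, and dehydration of the hydroxy ketone could stall. The fallback forms the ether by alkylation of a saturated ketone and introduces the double bond afterwards. It sets out from compound 2. O-Alkylation with 2-chlorocyclopentanone (K2CO3, acetone, reflux) should give 2-(2,3,4-tribromo-6-methoxyphenoxy)cyclopentan-1-one F3. Silylation under equilibrating conditions (TMSCl, NaI, Et3N, MeCN) should enolize towards the more acidic aryloxy-bearing carbon and give trimethyl{[2-(2,3,4-tribromo-6-methoxyphenoxy)cyclopent-1-en-1-yl]oxy}silane F4. Saegusa–Ito oxidation with Pd(OAc)2 in MeCN at rt then places the double bond between C6 and C5 and comes back to the route at compound 6.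

Step 4. Silylation could take the γ-proton instead of the α′-proton, and the diene could shift its double bonds by 1,5-hydrogen migration, dimerize by Diels–Alder reaction or hydrolyse before it meets the carbene. The fallback keeps the carbene insertion but runs it one oxidation level lower, on a stable cyclopentene silyl enol ether, and aromatizes afterwards. It sets out from compound 2, which is alkylated as described above to 2-(2,3,4-tribromo-6-methoxyphenoxy)cyclopentan-1-one F3. Kinetic enolization away from the aryloxy group (LiN(SiMe3)2, TMSCl, THF, −78 °C) should give trimethyl{[5-(2,3,4-tribromo-6-methoxyphenoxy)cyclopent-1-en-1-yl]oxy}silane F5. Bromoform and KOtBu in pentane at −20 °C should give 6,6-dibromo-2-(2,3,4-tribromo-6-methoxyphenoxy)-1-(trimethylsilyloxy)bicyclo[3.1.0]hexane F6. On warming this opens with loss of the silyl group to 2-bromo-6-(2,3,4-tribromo-6-methoxyphenoxy)cyclohex-2-en-1-one F7. Dehydrogenation with DDQ in dioxane at reflux aromatizes the ring and comes back to the route at compound 11.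

**Further compounds**

F1 | step 5 | 2-bromo-6-(2,3,4-tribromo-6-methoxyphenoxy)benzaldehyde | COc1cc(Br)c(Br)c(Br)c1Oc1cccc(Br)c1C=O
F2 | step 5 | 2-bromo-6-(2,3,4-tribromo-6-methoxyphenoxy)phenyl formate | COc1cc(Br)c(Br)c(Br)c1Oc1cccc(Br)c1OC=O
F3 | step 3 | 2-(2,3,4-tribromo-6-methoxyphenoxy)cyclopentan-1-one (racemic) | COc1cc(Br)c(Br)c(Br)c1OC1CCCC1=O
F4 | step 3 | trimethyl{[2-(2,3,4-tribromo-6-methoxyphenoxy)cyclopent-1-en-1-yl]oxy}silane | COc1cc(Br)c(Br)c(Br)c1OC1=C(O[Si](C)(C)C)CCC1
F5 | step 4 | trimethyl{[5-(2,3,4-tribromo-6-methoxyphenoxy)cyclopent-1-en-1-yl]oxy}silane (racemic) | COc1cc(Br)c(Br)c(Br)c1OC1CCC=C1O[Si](C)(C)C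
F6 | step 4 | 6,6-dibromo-2-(2,3,4-tribromo-6-methoxyphenoxy)-1-(trimethylsilyloxy)bicyclo[3.1.0]hexane (racemic, cis-fused, aryloxy centre as a mixture) | C[Si](C)(C)O[C@]12C(Oc3c(OC)cc(Br)c(Br)c3Br)CC[C@H]1C2(Br)Br
F7 | step 4 | 2-bromo-6-(2,3,4-tribromo-6-methoxyphenoxy)cyclohex-2-en-1-one (racemic) | COc1cc(Br)c(Br)c(Br)c1OC1CCC=C(Br)C1=O
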